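**Plan**
- Retrosynthesis: after removal of two silyl groups, ring C is opened at O1–C2 and at C4–C4a to give ester 16, the aryl (3R)-3-hydroxy-3-arylpropanoate of the ring-A phenol 8. The ester is cut to 8 and an aroylketene (from 4-hydroxybenzoic acid and Meldrum's acid). Phenol 8 is cut at the C8–prenyl bond and traced to 3-hydroxy-4,5-dimethoxybenzaldehyde.
- Enabling feature: ring A is pentasubstituted and C4a is its only CH. C4a lies ortho to O1 (1,3-related through C8a), and C2 is a benzylic C–O carbon. An acyl group parked on O1 as an ester (an O1–C4 bond that is absent from the target) can therefore shift only to C4a, after which the freed O1 attacks C2.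
- Forward order: ring A is dressed first (silylation, Baeyer–Villiger, MOM-directed lithiation/prenylation). The C2–C3–C4 chain is then hung on O1 as a β-keto ester and reduced. Ring C is closed last by a one-pot photo-Fries shift/Mitsunobu etherification, followed by desilylation.
- Stereochemistry: C2, the only stereocentre, is set as the (R)-carbinol by Ru–TsDPEN transfer hydrogenation (step 9) and inverted to (S) by the SN2 ring closure (step 10).

Key step: step 10

Assumption: the transfer hydrogenation of step 9 is taken to follow the usual aryl-ketone sense of the TsDPEN–Ru catalysts ((R,R)-ligand gives the (R)-carbinol); the mirror-image catalyst would be used if the sense proved opposite.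

**Route**

Step 1
Reactants: 1 3-hydroxy-4,5-dimethoxybenzaldehyde
Product: 2 3,4-dimethoxy-5-[(triisopropylsilyl)oxy]benzaldehyde
Conditions: TIPSCl, imidazole, DMF, rt
Reagents that add atoms: chlorotriisopropylsilane CC(C)[Si](Cl)(C(C)C)C(C)C
Why: Silyl ether formation at the only phenol; the bulky, weakly coordinating TIPS group should later shield the neighbouring ring CH from metalation and should survive acid, light and Mitsunobu conditions until the last step.

Step 2
Reactants: 2 3,4-dimethoxy-5-[(triisopropylsilyl)oxy]benzaldehyde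
Product: 4 3,4-dimethoxy-5-[(triisopropylsilyl)oxy]phenol, via aryl formate 3 (not isolated)
Conditions: mCPBA, CH2Cl2, 0 °C → rt; then Et3N (cat.), MeOH, rt
Reagents that add atoms: 3-chloroperoxybenzoic acid OOC(=O)c1cccc(Cl)c1
Why: Baeyer–Villiger oxidation in which the electron-rich aryl group (para-methoxy) migrates in the Criegee intermediate to give the aryl formate, which mild methanolysis should cleave without touching the TIPS ether.

Step 3
Reactants: 4 3,4-dimethoxy-5-[(triisopropylsilyl)oxy]phenol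
Product: 5 [2,3-dimethoxy-5-(methoxymethoxy)phenoxy]triisopropylsilane
Conditions: MOMCl, i-Pr2NEt, CH2Cl2, 0 °C → rt
Reagents that add atoms: chloromethyl methyl ether COCCl
Why: O-Alkylation of the phenol (Williamson type) puts a strong ortho-directing MOM group on the oxygen that becomes O1.

Step 4
Reactants: 5 [2,3-dimethoxy-5-(methoxymethoxy)phenoxy]triisopropylsilane
Product: 7 [2,3-dimethoxy-5-(methoxymethoxy)-4-(3-methylbut-2-en-1-yl)phenoxy]triisopropylsilane, via aryllithium 6 (not isolated)
Conditions: n-BuLi, THF, 0 °C; then CuBr·SMe2 (10 mol %), prenyl bromide, −78 °C → rt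
Reagents that add atoms: 1-bromo-3-methylbut-2-ene (prenyl bromide) CC(C)=CCBr
Why: Directed ortho-metalation should remove the proton of the ring CH between the chelating OMOM and OMe groups (the other CH is flanked by the bulky, non-coordinating OTIPS group), and the copper-mediated alkylation of the aryllithium should take place at the primary carbon of prenyl bromide.

Step 5
Reactants: 7 [2,3-dimethoxy-5-(methoxymethoxy)-4-(3-methylbut-2-en-1-yl)phenoxy]triisopropylsilane
Product: 8 3,4-dimethoxy-2-(3-methylbut-2-en-1-yl)-5-[(triisopropylsilyl)oxy]phenol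
Conditions: conc. HCl (cat.), MeOH, 40 °C
Reagents that add atoms: none
Why: Acid-catalysed acetal methanolysis of the MOM ether under dilute conditions that aryl TIPS ethers and ortho-prenyl phenols normally tolerate.

Step 6
Reactants: 9 4-hydroxybenzoic acid
Product: 11 4-[(triisopropylsilyl)oxy]benzoic acid, via bis-silyl ester 10 (not isolated)
Conditions: TIPSCl (2.2 equiv), imidazole, DMF, rt; then K2CO3, THF/MeOH/H2O, rt; 1 M HCl to pH 4
Reagents that add atoms: chlorotriisopropylsilane CC(C)[Si](Cl)(C(C)C)C(C)C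
Why: Exhaustive silylation followed by selective hydrolysis of the labile silyl ester should leave the aryl silyl ether in place.

Step 7
Reactants: 11 4-[(triisopropylsilyl)oxy]benzoic acid; 12 2,2-dimethyl-1,3-dioxane-4,6-dione (Meldrum's acid)
Product: 13 5-(hydroxy{4-[(triisopropylsilyl)oxy]phenyl}methylidene)-2,2-dimethyl-1,3-dioxane-4,6-dione
Conditions: DCC, DMAP, CH2Cl2, 0 °C → rt
Reagents that add atoms: none
Why: Carbodiimide activation and DMAP acyl transfer (Steglich type) should C-acylate Meldrum's acid to the enolised acyl Meldrum's acid.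

Step 8
Reactants: 13 5-(hydroxy{4-[(triisopropylsilyl)oxy]phenyl}methylidene)-2,2-dimethyl-1,3-dioxane-4,6-dione; 8 3,4-dimethoxy-2-(3-methylbut-2-en-1-yl)-5-[(triisopropylsilyl)oxy]phenol
Product: 15 3,4-dimethoxy-2-(3-methylbut-2-en-1-yl)-5-[(triisopropylsilyl)oxy]phenyl 3-oxo-3-{4-[(triisopropylsilyl)oxy]phenyl}propanoate, via aroylketene 14 (not isolated)
Conditions: toluene, 110 °C
Reagents that add atoms: none
Why: Thermal retro-[4+2] loss of acetone and CO2 from the acyl Meldrum's acid gives an aroylketene that the phenol traps (the classical β-keto ester synthesis), so the temporary O1–C4 ester bond should form without acid or base.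

Step 9
Reactants: 15 3,4-dimethoxy-2-(3-methylbut-2-en-1-yl)-5-[(triisopropylsilyl)oxy]phenyl 3-oxo-3-{4-[(triisopropylsilyl)oxy]phenyl}propanoate
Product: 16 3,4-dimethoxy-2-(3-methylbut-2-en-1-yl)-5-[(triisopropylsilyl)oxy]phenyl (3R)-3-hydroxy-3-{4-[(triisopropylsilyl)oxy]phenyl}propanoate
Conditions: RuCl[(R,R)-TsDPEN](p-cymene) (1 mol %), HCO2H/Et3N (5:2), CH2Cl2, rt
Reagents that add atoms: none
Why: Noyori asymmetric transfer hydrogenation of an aryl ketone activated as a β-keto ester, in which the Ru–H/N–H catalyst delivers hydride to one carbonyl face (aryl oriented by the CH/π contact with p-cymene) and should set the (R)-carbinol that becomes C2, while the prenyl alkene and the aryl ester are not reduced.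

Step 10
Reactants: 16 3,4-dimethoxy-2-(3-methylbut-2-en-1-yl)-5-[(triisopropylsilyl)oxy]phenyl (3R)-3-hydroxy-3-{4-[(triisopropylsilyl)oxy]phenyl}propanoate
Product: 18 (2S)-6,7-dimethoxy-8-(3-methylbut-2-en-1-yl)-5-[(triisopropylsilyl)oxy]-2-{4-[(triisopropylsilyl)oxy]phenyl}chroman-4-one, via ketol 17 (not isolated)
Conditions: hν (254 nm, quartz), degassed MeCN (0.005 M), rt; evaporate; PPh3, DIAD, toluene, −20 → 0 °C
Reagents that add atoms: none
Why: Excitation of the aryl ester cleaves the O1–acyl bond homolytically and the caged aryloxyl/acyl radical pair recombines at C4a, the only carbon of ring A that bears hydrogen (C8 carries the prenyl group, C6 a methoxy group), so that tautomerisation gives ketol 17 with the C4–C4a bond; PPh3/DIAD then turns the benzylic C2–OH into an oxyphosphonium leaving group that the chelated phenol O1–H displaces to form the O1–C2 bond. The closest known reaction types are the photo-Fries rearrangement of aryl esters and the intramolecular Mitsunobu etherification of 3-hydroxy-1-(2-hydroxyaryl)-3-arylpropan-1-ones to flavanones. Ring C closes in the 6-exo-tet mode. The C2 stereocentre is transferred, not created: SN2 displacement inverts the (R)-carbinol of step 9 to the (S)-aryl ether. The step needs acylation at C4a instead of radical escape, closure by O1 and not by the C5 oxygen, and substitution instead of ionisation or E1cB loss of the leaving group; the single free ortho position, the TIPS ether on the C5 oxygen and a cold, non-polar medium should secure these in that order. Phenol 8 formed by cage escape can be recovered and returned to step 8.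

Step 11
Reactants: 18 (2S)-6,7-dimethoxy-8-(3-methylbut-2-en-1-yl)-5-[(triisopropylsilyl)oxy]-2-{4-[(triisopropylsilyl)oxy]phenyl}chroman-4-one
Product: 19 (2S)-5-hydroxy-2-(4-hydroxyphenyl)-6,7-dimethoxy-8-(3-methylbut-2-en-1-yl)chroman-4-one
Conditions: TBAF, AcOH (1:1), THF, 0 °C → rt
Reagents that add atoms: none
Why: Fluoride-induced cleavage of both aryl silyl ethers, with acetic acid keeping the liberated phenols protonated so that base-induced opening of ring C (retro-oxa-Michael, which would racemise C2) should be avoided.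

**Compound list**

1 | 3-hydroxy-4,5-dimethoxybenzaldehyde | COc1cc(C=O)cc(O)c1OC | starting material
2 | 3,4-dimethoxy-5-[(triisopropylsilyl)oxy]benzaldehyde | COc1cc(C=O)cc(O[Si](C(C)C)(C(C)C)C(C)C)c1OC | intermediate
3 | 3,4-dimethoxy-5-[(triisopropylsilyl)oxy]phenyl formate | COc1cc(OC=O)cc(O[Si](C(C)C)(C(C)C)C(C)C)c1OC | intermediate
4 | 3,4-dimethoxy-5-[(triisopropylsilyl)oxy]phenol | COc1cc(O)cc(O[Si](C(C)C)(C(C)C)C(C)C)c1OC | intermediate
5 | [2,3-dimethoxy-5-(methoxymethoxy)phenoxy]triisopropylsilane | COCOc1cc(OC)c(OC)c(O[Si](C(C)C)(C(C)C)C(C)C)c1 | intermediate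
6 | 5,6-dimethoxy-2-(methoxymethoxy)-4-[(triisopropylsilyl)oxy]phenyllithium | [Li]c1c(OCOC)cc(O[Si](C(C)C)(C(C)C)C(C)C)c(OC)c1OC | intermediate
7 | [2,3-dimethoxy-5-(methoxymethoxy)-4-(3-methylbut-2-en-1-yl)phenoxy]triisopropylsilane | COCOc1cc(O[Si](C(C)C)(C(C)C)C(C)C)c(OC)c(OC)c1CC=C(C)C | intermediate
8 | 3,4-dimethoxy-2-(3-methylbut-2-en-1-yl)-5-[(triisopropylsilyl)oxy]phenol | COc1c(OC)c(O[Si](C(C)C)(C(C)C)C(C)C)cc(O)c1CC=C(C)C | intermediate
9 | 4-hydroxybenzoic acid | OC(=O)c1ccc(O)cc1 | starting material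
10 | triisopropylsilyl 4-[(triisopropylsilyl)oxy]benzoate | CC(C)[Si](OC(=O)c1ccc(O[Si](C(C)C)(C(C)C)C(C)C)cc1)(C(C)C)C(C)C | intermediate
11 | 4-[(triisopropylsilyl)oxy]benzoic acid | OC(=O)c1ccc(O[Si](C(C)C)(C(C)C)C(C)C)cc1 | intermediate
12 | 2,2-dimethyl-1,3-dioxane-4,6-dione (Meldrum's acid) | CC1(C)OC(=O)CC(=O)O1 | starting material
13 | 5-(hydroxy{4-[(triisopropylsilyl)oxy]phenyl}methylidene)-2,2-dimethyl-1,3-dioxane-4,6-dione | CC1(C)OC(=O)C(=C(O)c2ccc(O[Si](C(C)C)(C(C)C)C(C)C)cc2)C(=O)O1 | intermediate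
14 | 3-oxo-3-{4-[(triisopropylsilyl)oxy]phenyl}prop-1-en-1-one (aroylketene) | O=C=CC(=O)c1ccc(O[Si](C(C)C)(C(C)C)C(C)C)cc1 | intermediate
15 | 3,4-dimethoxy-2-(3-methylbut-2-en-1-yl)-5-[(triisopropylsilyl)oxy]phenyl 3-oxo-3-{4-[(triisopropylsilyl)oxy]phenyl}propanoate | COc1c(OC)c(O[Si](C(C)C)(C(C)C)C(C)C)cc(OC(=O)CC(=O)c2ccc(O[Si](C(C)C)(C(C)C)C(C)C)cc2)c1CC=C(C)C | intermediate
16 | 3,4-dimethoxy-2-(3-methylbut-2-en-1-yl)-5-[(triisopropylsilyl)oxy]phenyl (3R)-3-hydroxy-3-{4-[(triisopropylsilyl)oxy]phenyl}propanoate | COc1c(OC)c(O[Si](C(C)C)(C(C)C)C(C)C)cc(OC(=O)C[C@@H](O)c2ccc(O[Si](C(C)C)(C(C)C)C(C)C)cc2)c1CC=C(C)C | intermediate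
17 | (3R)-3-hydroxy-1-{2-hydroxy-4,5-dimethoxy-3-(3-methylbut-2-en-1-yl)-6-[(triisopropylsilyl)oxy]phenyl}-3-{4-[(triisopropylsilyl)oxy]phenyl}propan-1-one | COc1c(OC)c(O[Si](C(C)C)(C(C)C)C(C)C)c(C(=O)C[C@@H](O)c2ccc(O[Si](C(C)C)(C(C)C)C(C)C)cc2)c(O)c1CC=C(C)C | intermediate
18 | (2S)-6,7-dimethoxy-8-(3-methylbut-2-en-1-yl)-5-[(triisopropylsilyl)oxy]-2-{4-[(triisopropylsilyl)oxy]phenyl}chroman-4-one | COc1c(O[Si](C(C)C)(C(C)C)C(C)C)c2c(c(CC=C(C)C)c1OC)O[C@H](c1ccc(O[Si](C(C)C)(C(C)C)C(C)C)cc1)CC2=O | intermediate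
19 | (2S)-5-hydroxy-2-(4-hydroxyphenyl)-6,7-dimethoxy-8-(3-methylbut-2-en-1-yl)chroman-4-one | COc1c(O)c2c(c(CC=C(C)C)c1OC)O[C@H](c1ccc(O)cc1)CC2=O | target

**Step count**

Total step count: 11. Longest linear sequence: 9 steps (steps 1–5, 8, 9, 10, 11).

**Steps most likely to fail**

1. Step 10. The configuration at C2 may erode during ring closure, either by ionisation of the para-silyloxybenzylic oxyphosphonium ion or by E1cB elimination to the chalcone followed by unselective reclosure; radical escape in the photochemical stage would only lower the yield. Fallback: a kinetic resolution replaces the stereospecific substitution. It sets out from ketol 17. Under the PPh3/DIAD conditions the part that eliminates gives the (E)-chalcone F1. NaOAc in EtOH at 60 °C closes F1, so that all material is collected as flavanone of low or no enantiomeric purity and treated as the racemic bis-silyl flavanone F2. Asymmetric transfer hydrogenation with RhCl[(R,R)-TsDPEN](C5Me5) and HCO2H/Et3N in EtOAc, run to about half conversion, should reduce the (2R)-enantiomer to the cis-(2R,4R)-flavan-4-ol F3. This follows from (4R)-selective hydride delivery combined with the cis preference of flavanone reduction. The unreacted (2S)-ketone is separated by chromatography and is 18, where the route is rejoined.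

2. Step 4. Metalation may occur at the other ring CH (between OMOM and OTIPS), or the silyl group may migrate within the aryllithium, placing the prenyl group at the wrong carbon. Fallback: a sigmatropic route replaces the metalation and also bypasses steps 3 and 5. It sets out from phenol 4. O-Alkylation with 3-chloro-3-methylbut-1-yne (CuCl2·2H2O cat., DBU, MeCN, 0 °C) gives the aryl 1,1-dimethylpropargyl ether F4. Semihydrogenation (H2, Pd/CaCO3 poisoned with Pb(OAc)2, quinoline, EtOAc) gives the aryl 1,1-dimethylallyl ether F5. Aromatic Claisen rearrangement (N,N-diethylaniline, 120 °C) through the chair transition state at the ortho carbon next to OMe, not the one next to the bulky OTIPS group, should deliver the ortho-prenyl phenol 8, where the route is rejoined.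

3. Step 9. The electron-rich aryl ester may be lost under the reducing medium (transesterification, or ketene formation from the enolate), or the electron-rich aroyl ketone may be reduced with insufficient facial selectivity. Fallback: the stereocentre is set on a simple alkyl β-keto ester before the aryl ester is made. It sets out from acyl Meldrum's acid 13.
   - Methanolysis (MeOH, reflux) gives the methyl β-keto ester F6.
   - Asymmetric hydrogenation ([RuCl(p-cymene)((S)-BINAP)]Cl, H2 10 bar, MeOH, 50 °C) should give the methyl (3R)-β-hydroxy ester F7.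
   - TESCl/imidazole gives the triethylsilyl ether F8.
   - Me3SnOH in 1,2-dichloroethane at 80 °C gives the acid F9.
   - Steglich esterification with phenol 8 (DCC, DMAP, CH2Cl2) gives the aryl ester F10.
   - AcOH/THF/H2O removes the alkyl TES group selectively and gives 16, where the route is rejoined.

Further compounds
F1 | step 10 | (E)-1-{2-hydroxy-4,5-dimethoxy-3-(3-methylbut-2-en-1-yl)-6-[(triisopropylsilyl)oxy]phenyl}-3-{4-[(triisopropylsilyl)oxy]phenyl}prop-2-en-1-one | COc1c(OC)c(O[Si](C(C)C)(C(C)C)C(C)C)c(C(=O)/C=C/c2ccc(O[Si](C(C)C)(C(C)C)C(C)C)cc2)c(O)c1CC=C(C)C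
F2 | step 10 | racemic 6,7-dimethoxy-8-(3-methylbut-2-en-1-yl)-5-[(triisopropylsilyl)oxy]-2-{4-[(triisopropylsilyl)oxy]phenyl}chroman-4-one | COc1c(O[Si](C(C)C)(C(C)C)C(C)C)c2c(c(CC=C(C)C)c1OC)OC(c1ccc(O[Si](C(C)C)(C(C)C)C(C)C)cc1)CC2=O
F3 | step 10 | (2R,4R)-6,7-dimethoxy-8-(3-methylbut-2-en-1-yl)-5-[(triisopropylsilyl)oxy]-2-{4-[(triisopropylsilyl)oxy]phenyl}chroman-4-ol | COc1c(O[Si](C(C)C)(C(C)C)C(C)C)c2c(c(CC=C(C)C)c1OC)O[C@@H](c1ccc(O[Si](C(C)C)(C(C)C)C(C)C)cc1)C[C@H]2O
F4 | step 4 | {2,3-dimethoxy-5-[(2-methylbut-3-yn-2-yl)oxy]phenoxy}triisopropylsilane | COc1cc(OC(C)(C)C#C)cc(O[Si](C(C)C)(C(C)C)C(C)C)c1OC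
F5 | step 4 | {2,3-dimethoxy-5-[(2-methylbut-3-en-2-yl)oxy]phenoxy}triisopropylsilane | COc1cc(OC(C)(C)C=C)cc(O[Si](C(C)C)(C(C)C)C(C)C)c1OC
F6 | step 9 | methyl 3-oxo-3-{4-[(triisopropylsilyl)oxy]phenyl}propanoate | COC(=O)CC(=O)c1ccc(O[Si](C(C)C)(C(C)C)C(C)C)cc1
F7 | step 9 | methyl (3R)-3-hydroxy-3-{4-[(triisopropylsilyl)oxy]phenyl}propanoate | COC(=O)C[C@@H](O)c1ccc(O[Si](C(C)C)(C(C)C)C(C)C)cc1
F8 | step 9 | methyl (3R)-3-[(triethylsilyl)oxy]-3-{4-[(triisopropylsilyl)oxy]phenyl}propanoate | COC(=O)C[C@@H](O[Si](CC)(CC)CC)c1ccc(O[Si](C(C)C)(C(C)C)C(C)C)cc1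
F9 | step 9 | (3R)-3-[(triethylsilyl)oxy]-3-{4-[(triisopropylsilyl)oxy]phenyl}propanoic acid | OC(=O)C[C@@H](O[Si](CC)(CC)CC)c1ccc(O[Si](C(C)C)(C(C)C)C(C)C)cc1
F10 | step 9 | 3,4-dimethoxy-2-(3-methylbut-2-en-1-yl)-5-[(triisopropylsilyl)oxy]phenyl (3R)-3-[(triethylsilyl)oxy]-3-{4-[(triisopropylsilyl)oxy]phenyl}propanoate | COc1c(OC)c(O[Si](C(C)C)(C(C)C)C(C)C)cc(OC(=O)C[C@@H](O[Si](CC)(CC)CC)c2ccc(O[Si](C(C)C)(C(C)C)C(C)C)cc2)c1CC=C(C)C
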